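The leftover comes first. At gamma's last reading, 80.0 min, D holds 14.8% of the Q charged and the other 85.2% is not D, yet D gained 4.9 percentage points between 15.0 min and 30.0 min and then 1.3 points over the last 20.0 min.

| flask | Q | X | remark | time |
|---|---|---|---|---|
| delta | 0.30 M | 110 mM (held) | the very flask that is asked about, followed so far |  |
| gamma | 0.60 M | 110 mM (held) | run made earlier |  |
| flask | 0.30 M | 110 mM (held) |  | 2.0 h |

| run | time / min | D / % |
|---|---|---|
| delta | 4.00 | 1.0 |
| delta | 6.00 | 2.6 |
| delta | 10.0 | 4.7 |
| delta | 20.0 | 9.0 |
| delta | 30.0 | 12.9 |
| delta | 50.0 | 18.9 |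
| gamma | 6.00 | 2.0 |
| gamma | 15.0 | 5.1 |
| gamma | 30.0 | 10.0 |
| gamma | 50.0 | 12.1 |
| gamma | 60.0 | 13.5 |
| gamma | 80.0 | 14.8 |

(each reading ± 0.5 percentage points)

- in percentages every species weighs as the Q in it: one Z counts as two
- at the start none of L is dissolved
- steps thought possible: X <-> L; Q + L -> D; L + D -> G; 2 Q -> Z

- D at 2.0 h, in percent of the Q charged
- the change that raises the amount of D at 2.0 h, in percent of the Q charged most ("none" if none brings more than 2 percentage points) (oak / cedar / none)
- amount of D at 2.0 h, in percent of the Q charged, after oak

- oak: doubling the transfer coefficient of X, all else as stated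
- cedar: doubling the saturation concentration of X, all else as stated

In the first instants there is no L, so there is no D. X feeds L, and delta shows D at 4.00 min, much sooner than the 2.0 h asked, so the rise of L is a short opening.

In the middle, with L steady, Q + L to D is pseudo-first-order in Q: the pace of D follows Q. My reading of gamma's leftover is that Q leaves by pairing into Z, which needs no L and goes with the square of Q. If that pairing sets the fall of Q, a charge twice as large runs the same course in half the time and makes the same molar D, which is half as much in percent of its own charge.

At the end comes a knee. Gamma's slows after 30.0 min, so delta's belongs near 60.0 min, and delta still gained 6 points from 30.0 min to 50.0 min. This gives the stretched reading S, delta's D at a time t taken as double gamma's D at t/2: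

S = 2 × 13.5% (gamma at 60.0 min) = 27.0%

So I expect about S. Oak shortens the opening and should add little. Cedar raises the L each Q meets, so it is my choice.

The forecast gives 29.5% (25% to 34%), cedar as best, and 34% (28% to 42%) after oak: “Extrapolating with further decay gives about 29-30% at 2 h”; its D is higher than S.

The flask gives 25.9%, and the best change is cedar, worth 11 points against 2.2 points for oak, which reaches 28.2%. Z then holds 67.3%, more than D, and S stands 1.1 points above the flask's D.

    X ⇌ L, rate k1*(csat - [L]) (kL = 9.60 h⁻¹)
    Q + L → D (k = 6.90 M⁻¹ h⁻¹)
    L + D → G (k = 0.420 M⁻¹ h⁻¹)
    2 Q → Z (k = 5.70 M⁻¹ h⁻¹)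

On delta read at 30 min, the stretch takes gamma at 15.0 min and gives 10.2%. The computed D is 13.3%, so at 30 min the stretch reads 3.1 points low, whereas at 2.0 h it read 1.1 points high.

Readings and results were computed for an exercise; the scatter is artificial.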